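**Retrosynthetic overview**

- Labels: ring A is the 4-hydroxy-3,5-dimethoxyphenyl group on C7; C8 carries C9H2OH; O3' (on C7) and O4' (on C8) are the dioxane oxygens on C3' and C4' of benzo ring B, whose C1' carries the propenal.
- Feature used: O4'–C4' is para and O3'–C3' meta to C1', so a formyl group at C1' activates a fluoride at C4' for displacement, while O3' can enter as a phenoxide at C7, the benzylic carbon of a C7–C8 epoxide.
- 12 ⇒ (cleavage of two benzyl ethers; Wittig extension of the C1' formyl group) trans-benzodioxane aldehyde 10 ⇒ (C7–O3' and C4'–O4' in one pot) cis-epoxide 7 + 4-fluoro-3-hydroxybenzaldehyde 8.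
- 7 ⇒ asymmetric epoxidation of (Z)-alkene 6 ⇒ semihydrogenation of alkyne 5 ⇒ Sonogashira coupling of aryl iodide 3 (from 2,6-dimethoxyphenol 1) with benzyl propargyl ether 4.
- Ring order: rings A and B are bought; the 1,4-dioxane ring is the only ring made (step 6). Both stereocentres are set in step 5; step 6 inverts C7 and retains C8.

Key step: step 6

Remark: the sense of induction in step 5 is assigned by analogy with cis-β-methylstyrene, which gives its (1R,2S)-oxide with the (R,R) catalyst; the antipodal catalyst would be used should the assignment prove reversed.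

**Route**

Step 1
Reactants: 1 2,6-dimethoxyphenol
Product: 2 4-iodo-2,6-dimethoxyphenol
Conditions: NIS (1.0 equiv), MeCN, 0 °C to rt, dark
Reagents that add atoms: N-iodosuccinimide, O=C1CCC(=O)N1I
Why: Electrophilic aromatic iodination, in which the free hydroxyl group is the strongest donor and directs iodine to its para position (C4), both ortho positions being occupied by methoxy groups.

Step 2
Reactants: 2 4-iodo-2,6-dimethoxyphenol
Product: 3 2-(benzyloxy)-5-iodo-1,3-dimethoxybenzene
Conditions: BnBr, K2CO3, DMF, 60 °C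
Reagents that add atoms: benzyl bromide, BrCc1ccccc1
Why: Williamson ether synthesis (SN2 of the phenoxide on benzyl bromide), which masks the phenol so that the later benzylic epoxide cannot open through a para-quinone methide.

Step 3
Reactants: 3 2-(benzyloxy)-5-iodo-1,3-dimethoxybenzene; 4 benzyl propargyl ether
Product: 5 2-(benzyloxy)-5-[3-(benzyloxy)prop-1-yn-1-yl]-1,3-dimethoxybenzene
Conditions: PdCl2(PPh3)2 (2 mol %), CuI (4 mol %), Et3N–THF, degassed, rt to 45 °C
Reagents that add atoms: none
Why: Sonogashira coupling, in which oxidative addition of the aryl iodide to zerovalent palladium, transmetalation from the copper acetylide of 4 and reductive elimination join ring A to the C7–C8–C9 chain.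

Step 4
Reactants: 5 2-(benzyloxy)-5-[3-(benzyloxy)prop-1-yn-1-yl]-1,3-dimethoxybenzene
Product: 6 (Z)-2-(benzyloxy)-5-[3-(benzyloxy)prop-1-en-1-yl]-1,3-dimethoxybenzene
Conditions: H2 (1 atm), Pd/CaCO3 poisoned with Pb(OAc)2, quinoline, EtOAc, rt
Reagents that add atoms: none
Why: Lindlar semihydrogenation, in which syn delivery of one equivalent of hydrogen on the lead-poisoned palladium surface gives the (Z)-alkene and the poisoned catalyst should leave both benzyl ethers and the product alkene untouched.

Step 5
Reactants: 6 (Z)-2-(benzyloxy)-5-[3-(benzyloxy)prop-1-en-1-yl]-1,3-dimethoxybenzene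
Product: 7 (2R,3S)-2-[4-(benzyloxy)-3,5-dimethoxyphenyl]-3-[(benzyloxy)methyl]oxirane
Conditions: (R,R)-(salen)MnCl (5 mol %; salen = N,N'-bis(3,5-di-tert-butylsalicylidene)-1,2-cyclohexanediamine dianion), 4-phenylpyridine N-oxide (20 mol %), aq. NaOCl buffered to pH 11.3 (Na2HPO4), CH2Cl2, 0 °C
Reagents that add atoms: sodium hypochlorite, [Na+].[O-]Cl
Why: Jacobsen–Katsuki epoxidation, for which cis-disubstituted aryl alkenes are the best substrate class; side-on approach of the (Z)-alkene to the manganese oxo species of the (R,R) catalyst should give the cis-epoxide with C7 R and C8 S, and the basic medium protects the acid-sensitive benzylic epoxide.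

Step 6
Reactants: 7 (2R,3S)-2-[4-(benzyloxy)-3,5-dimethoxyphenyl]-3-[(benzyloxy)methyl]oxirane; 8 4-fluoro-3-hydroxybenzaldehyde
Product: 10 (2S,3S)-3-[4-(benzyloxy)-3,5-dimethoxyphenyl]-2-[(benzyloxy)methyl]-2,3-dihydro-1,4-benzodioxine-6-carbaldehyde, via caesium alkoxide 9 (not isolated)
Conditions: 8 (1.3 equiv), Cs2CO3 (2.5 equiv), DMSO, 70 °C, then 110 °C
Reagents that add atoms: none
Why: Cs2CO3 converts 8 into its phenoxide, whose O3' opens the cis-epoxide by SN2 at benzylic C7 with inversion to give alkoxide 9; the C8 oxygen of 9 then adds to C4' ipso to fluorine, the Meisenheimer adduct is stabilised by the para formyl group, and loss of fluoride completes an addition–elimination (SNAr). The closest known reactions are the base-mediated opening of 3-arylglycidyl ethers by phenols at the benzylic carbon and the alkoxide ring closure of 2-(2-fluoroaryloxy)ethanols bearing a para formyl group to 1,4-benzodioxanes. The dioxane ring closes in a 6-exo-trig sense by attack of the tethered alkoxide on the arene carbon C4'. No stereocentre is created: C7 is inverted and C8 retained, so the (7R,8S)-cis-epoxide maps onto the (7S,8S)-trans-dioxane. The step needs attack at C7 and not C8, which benzylic activation by ring A and inductive deactivation of C8 by the C9 benzyloxy group should secure, and it needs a clean SN2 course, which the basic medium and the only weakly donating, twisted 4-benzyloxy group favour. Ring B regiochemistry follows from the fixed positions of OH (C3') and F (C4') in 8, a Smiles shift of the aryl group to the C8 oxygen being disfavoured because C3' is meta to the formyl group.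

Step 7
Reactants: 10 (2S,3S)-3-[4-(benzyloxy)-3,5-dimethoxyphenyl]-2-[(benzyloxy)methyl]-2,3-dihydro-1,4-benzodioxine-6-carbaldehyde
Product: 11 (E)-3-{(2S,3S)-3-[4-(benzyloxy)-3,5-dimethoxyphenyl]-2-[(benzyloxy)methyl]-2,3-dihydro-1,4-benzodioxin-6-yl}prop-2-enal
Conditions: Ph3P=CHCHO (1.3 equiv), toluene, 80 °C
Reagents that add atoms: (triphenylphosphoranylidene)acetaldehyde, O=CC=P(c1ccccc1)(c1ccccc1)c1ccccc1
Why: Wittig reaction with a formyl-stabilised ylide, which under thermal, neutral conditions gives the (E)-enal and leaves the ethers and both dioxane stereocentres untouched.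

Step 8
Reactants: 11 (E)-3-{(2S,3S)-3-[4-(benzyloxy)-3,5-dimethoxyphenyl]-2-[(benzyloxy)methyl]-2,3-dihydro-1,4-benzodioxin-6-yl}prop-2-enal
Product: 12 (E)-3-[(2S,3S)-3-(4-hydroxy-3,5-dimethoxyphenyl)-2-(hydroxymethyl)-2,3-dihydro-1,4-benzodioxin-6-yl]prop-2-enal
Conditions: BCl3 (6 equiv), C6HMe5 (8 equiv), CH2Cl2, −78 to −40 °C; aq. NaHCO3 quench
Reagents that add atoms: none
Why: Lewis-acid ether cleavage with a non-basic cation scavenger, in which BCl3 activates each benzyl ether oxygen and pentamethylbenzene takes up the benzyl cation by Friedel–Crafts alkylation so that ring A is not C-benzylated, while at low temperature the aryl methyl ethers, the enal and the dioxane ring should survive and no stereocentre is touched.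

**Compound list**

1 | 2,6-dimethoxyphenol | COc1cccc(OC)c1O | starting material
2 | 4-iodo-2,6-dimethoxyphenol | COc1cc(I)cc(OC)c1O | intermediate
3 | 2-(benzyloxy)-5-iodo-1,3-dimethoxybenzene | COc1cc(I)cc(OC)c1OCc1ccccc1 | intermediate
4 | benzyl propargyl ether, 3-(benzyloxy)prop-1-yne | C#CCOCc1ccccc1 | starting material
5 | 2-(benzyloxy)-5-[3-(benzyloxy)prop-1-yn-1-yl]-1,3-dimethoxybenzene | COc1cc(C#CCOCc2ccccc2)cc(OC)c1OCc1ccccc1 | intermediate
6 | (Z)-2-(benzyloxy)-5-[3-(benzyloxy)prop-1-en-1-yl]-1,3-dimethoxybenzene | COc1cc(/C=C\COCc2ccccc2)cc(OC)c1OCc1ccccc1 | intermediate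
7 | (2R,3S)-2-[4-(benzyloxy)-3,5-dimethoxyphenyl]-3-[(benzyloxy)methyl]oxirane, cis, C7 R and C8 S | COc1cc(cc(OC)c1OCc1ccccc1)[C@H]1O[C@H]1COCc1ccccc1 | intermediate
8 | 4-fluoro-3-hydroxybenzaldehyde | O=Cc1ccc(F)c(O)c1 | starting material
9 | caesium (1S,2S)-3-(benzyloxy)-1-[4-(benzyloxy)-3,5-dimethoxyphenyl]-1-(2-fluoro-5-formylphenoxy)propan-2-olate | COc1cc(cc(OC)c1OCc1ccccc1)[C@H](Oc1cc(C=O)ccc1F)[C@@H]([O-])COCc1ccccc1.[Cs+] | intermediate
10 | (2S,3S)-3-[4-(benzyloxy)-3,5-dimethoxyphenyl]-2-[(benzyloxy)methyl]-2,3-dihydro-1,4-benzodioxine-6-carbaldehyde, trans | COc1cc(cc(OC)c1OCc1ccccc1)[C@@H]1Oc2cc(C=O)ccc2O[C@H]1COCc1ccccc1 | intermediate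
11 | (E)-3-{(2S,3S)-3-[4-(benzyloxy)-3,5-dimethoxyphenyl]-2-[(benzyloxy)methyl]-2,3-dihydro-1,4-benzodioxin-6-yl}prop-2-enal | COc1cc(cc(OC)c1OCc1ccccc1)[C@@H]1Oc2cc(/C=C/C=O)ccc2O[C@H]1COCc1ccccc1 | intermediate
12 | (E)-3-[(2S,3S)-3-(4-hydroxy-3,5-dimethoxyphenyl)-2-(hydroxymethyl)-2,3-dihydro-1,4-benzodioxin-6-yl]prop-2-enal | COc1cc([C@@H]2Oc3cc(/C=C/C=O)ccc3O[C@H]2CO)cc(OC)c1O | target

**Step count**

Total steps: 8. Longest linear sequence: 8 steps (1 to 12).

**Steps most likely to fail, with fallbacks**

Step 6. The carbonate may generate too little C8 alkoxide for the ring closure, and the opening may lose its SN2 course at C7 (attack at C8, or partial ionisation at the benzylic carbon). The fallback makes the two bonds separately and closes the ring by palladium catalysis instead of SNAr. It sets out from epoxide 7. Opening with commercial 4-bromo-3-hydroxybenzaldehyde (O=Cc1ccc(Br)c(O)c1; K2CO3, DMF, 70 °C), whose bromide is not displaced at this temperature, should give 4-bromo-3-{[(1S,2S)-3-(benzyloxy)-1-[4-(benzyloxy)-3,5-dimethoxyphenyl]-2-hydroxypropyl]oxy}benzaldehyde F1, on which the regio- and stereochemistry of the opening can be checked. Intramolecular Pd-catalysed aryl ether formation (Pd(OAc)2, 2-(di-tert-butylphosphino)-1,1'-binaphthyl, Cs2CO3, toluene, 80 °C) does not break the C8–O bond and so keeps C8; it comes back to the route at 10.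

Step 5. The stepwise oxygen transfer from manganese to this electron-rich styrene may allow bond rotation in the radical intermediate, which leaks to the trans-epoxide and, after step 6, to the cis-dioxane. Enantiofacial discrimination may also be incomplete, and the epoxide may open on acidic surfaces. The fallback uses a concerted, alcohol-directed epoxidation and sets out from aryl iodide 3. Sonogashira coupling with propargyl alcohol (PdCl2(PPh3)2, CuI, Et3N–THF) should give 3-[4-(benzyloxy)-3,5-dimethoxyphenyl]prop-2-yn-1-ol F2. Semihydrogenation over Pd/CaCO3 poisoned with Pb(OAc)2 should give (Z)-3-[4-(benzyloxy)-3,5-dimethoxyphenyl]prop-2-en-1-ol F3. Sharpless asymmetric epoxidation (Ti(OiPr)4, L-(+)-diethyl tartrate, t-BuOOH, 4 Å molecular sieves, CH2Cl2, −20 °C) cannot isomerise the alkene and should give [(2S,3R)-3-[4-(benzyloxy)-3,5-dimethoxyphenyl]oxiran-2-yl]methanol F4. O-Benzylation (NaH, BnBr, cat. Bu4NI, THF, 0 °C) comes back to the route at 7.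

Step 8. BCl3 may ionise the benzylic C7–O3' bond of the dioxane or promote addition to the boron-activated enal while the slower primary benzyl ether is still being cleaved. The fallback removes the benzyl groups by neutral hydrogenolysis before the alkene exists and sets out from aldehyde 10. Hydrogenolysis (H2, Pd/C, EtOAc–MeOH, rt, stopped once the second benzyl ether is consumed) should give (2S,3S)-3-(4-hydroxy-3,5-dimethoxyphenyl)-2-(hydroxymethyl)-2,3-dihydro-1,4-benzodioxine-6-carbaldehyde F5. The Wittig reaction with Ph3P=CHCHO (THF, 65 °C), which tolerates free hydroxyl groups, then comes back to the route at target 12.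

**Further compounds**

F1 | step 6 | 4-bromo-3-{[(1S,2S)-3-(benzyloxy)-1-[4-(benzyloxy)-3,5-dimethoxyphenyl]-2-hydroxypropyl]oxy}benzaldehyde | COc1cc(cc(OC)c1OCc1ccccc1)[C@H](Oc1cc(C=O)ccc1Br)[C@@H](O)COCc1ccccc1
F2 | step 5 | 3-[4-(benzyloxy)-3,5-dimethoxyphenyl]prop-2-yn-1-ol | COc1cc(C#CCO)cc(OC)c1OCc1ccccc1
F3 | step 5 | (Z)-3-[4-(benzyloxy)-3,5-dimethoxyphenyl]prop-2-en-1-ol | COc1cc(/C=C\CO)cc(OC)c1OCc1ccccc1
F4 | step 5 | [(2S,3R)-3-[4-(benzyloxy)-3,5-dimethoxyphenyl]oxiran-2-yl]methanol | COc1cc(cc(OC)c1OCc1ccccc1)[C@H]1O[C@H]1CO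
F5 | step 8 | (2S,3S)-3-(4-hydroxy-3,5-dimethoxyphenyl)-2-(hydroxymethyl)-2,3-dihydro-1,4-benzodioxine-6-carbaldehyde | COc1cc(cc(OC)c1O)[C@@H]1Oc2cc(C=O)ccc2O[C@H]1CO
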